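**Retrosynthetic overview**
- Feature: the two methyl carbons on C3 and C4 of the oxolane are cis to each other and each trans to the aryl on the adjacent carbon (C2: 4-hydroxy-3-methoxyphenyl; C5: 3-hydroxy-4,5-dimethoxyphenyl). They are treated as the two CH2 ends of a CH2–S–CH2 bridge, i.e. a thiolane cis-fused to the oxolane across C3–C4.
- Target 19 ⇒ (O-debenzylation, C–S hydrogenolysis) cis-fused 1,3-diaryl thieno[3,4-c]furan 17 ⇒ (C2–aryl bond, exo capture of the bicyclic oxocarbenium ion) lactol acetate 12 + diarylzinc 16.
- 12 ⇒ lactone 10 ⇒ (3+2) cycloaddition of thiocarbonyl ylide 9 (from sulfide 8) to (R)-butenolide 7, which forms both future methyl C–C bonds, two stereocentres and the thiolane ring.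
- 7 ⇒ (S)-propargylic alcohol 5 ⇒ aldehyde 2 + methyl propiolate 3 by catalytic enantioselective alkynylation, which sets C5, the only stereocentre of external origin.
- Ring order: oxolane ring first (as the butenolide, step 3), thiolane second (step 4), thiolane opened again in step 9.

Key step: step 4

Assumption: the BINOL–titanium–zinc alkynylation keeps its usual sense with aryl aldehydes, (R)-BINOL directing the alkynyl group to the Re face and so giving the (S)-carbinol 5; the antipodal ligand would be used, with nothing else changed, if a Mosher-ester check on 5 showed the other sense.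

**Route**

Step 1
Reactants: 1 3-hydroxy-4,5-dimethoxybenzaldehyde
Product: 2 3-(benzyloxy)-4,5-dimethoxybenzaldehyde
Conditions: BnBr, K2CO3, DMF, rt
Reagents that add atoms: benzyl bromide, BrCc1ccccc1
Why: Williamson ether synthesis (SN2 O-alkylation of the phenoxide) should give a benzyl ether that withstands the organozinc, fluoride, hydride and Lewis acid steps and is removed by hydrogenolysis at the end.

Step 2
Reactants: 2 3-(benzyloxy)-4,5-dimethoxybenzaldehyde; 3 methyl propiolate
Product: 5 methyl (S)-4-[3-(benzyloxy)-4,5-dimethoxyphenyl]-4-hydroxybut-2-ynoate, via ethylzinc alkynide 4 (not isolated)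
Conditions: 3 (4 equiv), ZnEt2 (4 equiv), (R)-BINOL (40 mol%), HMPA, CH2Cl2, rt; Ti(OiPr)4 (1 equiv); then 2, rt; aq NH4Cl
Reagents that add atoms: none
Why: Catalytic enantioselective alkynylzinc addition to an aldehyde (BINOL–titanium-promoted alkynylation, known for methyl propiolate with aromatic aldehydes), in which the alkynylzinc 4 adds to the Re face of the aldehyde held on the chiral titanium BINOLate and so sets the (S)-carbinol that becomes C5 of the oxolane.

Step 3
Reactants: 5 methyl (S)-4-[3-(benzyloxy)-4,5-dimethoxyphenyl]-4-hydroxybut-2-ynoate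
Product: 7 (R)-5-[3-(benzyloxy)-4,5-dimethoxyphenyl]furan-2(5H)-one, via Z-hydroxy enoate 6 (not isolated)
Conditions: H2 (1 atm), Pd/CaCO3 poisoned with Pb(OAc)2, quinoline, EtOAc, rt; then PPTS (cat.), CH2Cl2, rt
Reagents that add atoms: none
Why: Lindlar-type cis-semihydrogenation gives the Z-γ-hydroxy enoate, which lactonises by acid-catalysed intramolecular transesterification without touching the carbinol centre, whose descriptor changes from S to R only because the CIP ranking of its neighbours changes.

Step 4
Reactants: 7 (R)-5-[3-(benzyloxy)-4,5-dimethoxyphenyl]furan-2(5H)-one; 8 chloromethyl trimethylsilylmethyl sulfide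
Product: 10 (3R,3aR,6aS)-3-[3-(benzyloxy)-4,5-dimethoxyphenyl]tetrahydro-1H-thieno[3,4-c]furan-1(3H)-one (cis-fused, aryl trans to the thiolane CH2 on C3a), via thiocarbonyl ylide 9 (not isolated)
Conditions: 8 (3 equiv, slow addition), CsF (5 equiv), MeCN, rt
Reagents that add atoms: none
Why: Fluoride attacks silicon in 8 and the resulting α-thio carbanion expels chloride from the other arm (1,3-elimination) to give the parent thiocarbonyl ylide 9, which adds as the 4π component across the electron-poor C3=C4 bond of butenolide 7 in a concerted, suprafacial 1,3-dipolar cycloaddition. The closest known reaction type is the fluoride-triggered thiocarbonyl ylide (3+2) cycloaddition to butenolides, maleates and acrylates that gives cis-fused or cis-3,4-disubstituted thiolanes. The thiolane ring is closed by the cycloaddition itself, the C3a–C4 and C6a–C6 bonds forming together on one face of the alkene, so no separate ring-closing event is involved. The new stereocentres C3a and C6a are cis to each other because the addition is suprafacial on a ring Z-alkene, and their absolute sense is dictated by the existing aryl-bearing stereocentre of 7, whose aryl group shields one face so that the dipole adds anti to it. The step needs π-facial selectivity and retention of the base-sensitive γ-stereocentre: the first is secured by the aryl group sitting on the ring carbon directly next to the alkene, the second by the low basicity of suspended CsF in MeCN at room temperature and by slow addition of 8 so that the ylide is consumed as it forms. The ylide is symmetric, so no regiochemical question arises.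

Step 5
Reactants: 10 (3R,3aR,6aS)-3-[3-(benzyloxy)-4,5-dimethoxyphenyl]tetrahydro-1H-thieno[3,4-c]furan-1(3H)-one
Product: 11 (3R,3aR,6aS)-3-[3-(benzyloxy)-4,5-dimethoxyphenyl]tetrahydro-1H,3H-thieno[3,4-c]furan-1-ol (both C1 epimers)
Conditions: i-Bu2AlH (1.1 equiv), CH2Cl2, −78 °C; aq potassium sodium tartrate
Reagents that add atoms: none
Why: Partial reduction of a γ-lactone to the lactol with i-Bu2AlH at low temperature stops at the aluminium hemiacetal and leaves sulfide and benzyl ether alone; the new anomeric centre forms as a mixture that is ionised in step 8.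

Step 6
Reactants: 11 (3R,3aR,6aS)-3-[3-(benzyloxy)-4,5-dimethoxyphenyl]tetrahydro-1H,3H-thieno[3,4-c]furan-1-ol
Product: 12 (3R,3aR,6aS)-3-[3-(benzyloxy)-4,5-dimethoxyphenyl]tetrahydro-1H,3H-thieno[3,4-c]furan-1-yl acetate (both C1 epimers)
Conditions: Ac2O, pyridine, DMAP (cat.), CH2Cl2, 0 °C → rt
Reagents that add atoms: acetic anhydride, CC(=O)OC(C)=O
Why: DMAP-catalysed O-acylation of the lactol installs the anomeric acetate as the leaving group for oxocarbenium ion formation.

Step 7
Reactants: 13 4-bromo-2-methoxyphenol
Product: 14 1-(benzyloxy)-4-bromo-2-methoxybenzene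
Conditions: BnBr, K2CO3, DMF, rt
Reagents that add atoms: benzyl bromide, BrCc1ccccc1
Why: Williamson ether synthesis masks the phenol so that the bromide can be converted into an organometallic reagent with the aryl carbon para to oxygen as the nucleophilic site.

Step 8
Reactants: 12 (3R,3aR,6aS)-3-[3-(benzyloxy)-4,5-dimethoxyphenyl]tetrahydro-1H,3H-thieno[3,4-c]furan-1-yl acetate; 14 1-(benzyloxy)-4-bromo-2-methoxybenzene
Product: 17 (1S,3R,3aR,6aS)-1-[4-(benzyloxy)-3-methoxyphenyl]-3-[3-(benzyloxy)-4,5-dimethoxyphenyl]tetrahydro-1H,3H-thieno[3,4-c]furan, via aryllithium 15 (not isolated), via diarylzinc 16 (not isolated)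
Conditions: 14 (3 equiv), n-BuLi, THF, −78 °C; ZnBr2 (0.5 equiv per Li), −78 → 0 °C; then 12, BF3·OEt2, CH2Cl2, −78 → −20 °C; aq NaHCO3
Reagents that add atoms: none
Why: Lewis acid-mediated C-arylation of a lactol acetate (C-glycosylation-type substitution through a cyclic oxocarbenium ion, BF3 ionising the acetate) with a diarylzinc made by bromine–lithium exchange and transmetalation, the aryl group being delivered to the convex face of the cis-fused bicyclic cation, anti to the thiolane CH2 on the adjacent ring-fusion carbon C6a, which sets C1 as S with the new aryl cis to the C3 aryl.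

Step 9
Reactants: 17 (1S,3R,3aR,6aS)-1-[4-(benzyloxy)-3-methoxyphenyl]-3-[3-(benzyloxy)-4,5-dimethoxyphenyl]tetrahydro-1H,3H-thieno[3,4-c]furan
Product: 18 (2S,3S,4R,5R)-2-[4-(benzyloxy)-3-methoxyphenyl]-5-[3-(benzyloxy)-4,5-dimethoxyphenyl]-3,4-dimethyloxolane
Conditions: Raney Ni (W-2), EtOH/THF, rt → 40 °C
Reagents that add atoms: none
Why: Raney nickel hydrogenolytic desulfurisation cleaves both C–S bonds of the thiolane and turns C4 and C6 into methyl groups without touching the four ring stereocentres, so the cis-dimethyl pattern follows from the cis ring fusion; short exposure at mild temperature is chosen to spare the benzylic C–O bonds, and any aryl benzyl ether lost early converges on the target in step 10.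

Step 10
Reactants: 18 (2S,3S,4R,5R)-2-[4-(benzyloxy)-3-methoxyphenyl]-5-[3-(benzyloxy)-4,5-dimethoxyphenyl]-3,4-dimethyloxolane
Product: 19 (2S,3S,4R,5R)-2-(4-hydroxy-3-methoxyphenyl)-5-(3-hydroxy-4,5-dimethoxyphenyl)-3,4-dimethyloxolane (target)
Conditions: H2 (1 atm), Pd/C (10%), EtOAc, rt
Reagents that add atoms: none
Why: Catalytic hydrogenolysis of the two aryl benzyl ethers over Pd/C in neutral EtOAc should be much faster than cleavage of the dialkyl-type benzylic C–O bonds of the oxolane, so both phenols are released with the ring and its stereocentres intact.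

**Compound list**
1 | 3-hydroxy-4,5-dimethoxybenzaldehyde | COc1cc(C=O)cc(O)c1OC | starting material
2 | 3-(benzyloxy)-4,5-dimethoxybenzaldehyde | COc1cc(C=O)cc(OCc2ccccc2)c1OC | intermediate
3 | methyl propiolate | C#CC(=O)OC | starting material
4 | methyl 3-(ethylzincio)prop-2-ynoate (ethylzinc alkynide) | CC[Zn]C#CC(=O)OC | intermediate
5 | methyl (S)-4-[3-(benzyloxy)-4,5-dimethoxyphenyl]-4-hydroxybut-2-ynoate | COC(=O)C#C[C@@H](O)c1cc(OCc2ccccc2)c(OC)c(OC)c1 | intermediate
6 | methyl (R,Z)-4-[3-(benzyloxy)-4,5-dimethoxyphenyl]-4-hydroxybut-2-enoate | COC(=O)/C=C\[C@@H](O)c1cc(OCc2ccccc2)c(OC)c(OC)c1 | intermediate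
7 | (R)-5-[3-(benzyloxy)-4,5-dimethoxyphenyl]furan-2(5H)-one | O=C1C=C[C@H](c2cc(OCc3ccccc3)c(OC)c(OC)c2)O1 | intermediate
8 | chloromethyl trimethylsilylmethyl sulfide | C[Si](C)(C)CSCCl | starting material
9 | thiocarbonyl ylide (methylenesulfonium methylide) | [CH2-][S+]=C | intermediate
10 | (3R,3aR,6aS)-3-[3-(benzyloxy)-4,5-dimethoxyphenyl]tetrahydro-1H-thieno[3,4-c]furan-1(3H)-one | O=C1O[C@@H](c2cc(OCc3ccccc3)c(OC)c(OC)c2)[C@@H]2CSC[C@H]12 | intermediate
11 | (3R,3aR,6aS)-3-[3-(benzyloxy)-4,5-dimethoxyphenyl]tetrahydro-1H,3H-thieno[3,4-c]furan-1-ol, both C1 epimers | OC1O[C@@H](c2cc(OCc3ccccc3)c(OC)c(OC)c2)[C@@H]2CSC[C@H]12 | intermediate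
12 | (3R,3aR,6aS)-3-[3-(benzyloxy)-4,5-dimethoxyphenyl]tetrahydro-1H,3H-thieno[3,4-c]furan-1-yl acetate, both C1 epimers | CC(=O)OC1O[C@@H](c2cc(OCc3ccccc3)c(OC)c(OC)c2)[C@@H]2CSC[C@H]12 | intermediate
13 | 4-bromo-2-methoxyphenol | COc1cc(Br)ccc1O | starting material
14 | 1-(benzyloxy)-4-bromo-2-methoxybenzene | COc1cc(Br)ccc1OCc1ccccc1 | intermediate
15 | [4-(benzyloxy)-3-methoxyphenyl]lithium | COc1cc([Li])ccc1OCc1ccccc1 | intermediate
16 | bis[4-(benzyloxy)-3-methoxyphenyl]zinc | COc1cc([Zn]c2ccc(OCc3ccccc3)c(OC)c2)ccc1OCc1ccccc1 | intermediate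
17 | (1S,3R,3aR,6aS)-1-[4-(benzyloxy)-3-methoxyphenyl]-3-[3-(benzyloxy)-4,5-dimethoxyphenyl]tetrahydro-1H,3H-thieno[3,4-c]furan | COc1cc([C@H]2O[C@@H](c3cc(OCc4ccccc4)c(OC)c(OC)c3)[C@@H]3CSC[C@H]23)ccc1OCc1ccccc1 | intermediate
18 | (2S,3S,4R,5R)-2-[4-(benzyloxy)-3-methoxyphenyl]-5-[3-(benzyloxy)-4,5-dimethoxyphenyl]-3,4-dimethyloxolane | COc1cc([C@H]2O[C@@H](c3cc(OCc4ccccc4)c(OC)c(OC)c3)[C@H](C)[C@@H]2C)ccc1OCc1ccccc1 | intermediate
19 | (2S,3S,4R,5R)-2-(4-hydroxy-3-methoxyphenyl)-5-(3-hydroxy-4,5-dimethoxyphenyl)-3,4-dimethyloxolane | COc1cc([C@H]2O[C@@H](c3cc(O)c(OC)c(OC)c3)[C@H](C)[C@@H]2C)ccc1O | target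

**Step count**
Total steps: 10. Longest linear sequence: 9 (steps 1–6 and 8–10, from aldehyde 1); step 7 is a one-step side branch.

**Steps most likely to fail**

Step 4 (key cycloaddition). Fluoride may deprotonate the γ-position of butenolide 7, giving the 2-oxidofuran and eroding the C5 configuration, or the short-lived ylide may consume itself faster than it adds. The fallback sets out from 7 and comes back at 10; it generates the same dipole without fluoride or any base, by thermal sila-Pummerer fragmentation of a different precursor. Commercial bis(trimethylsilylmethyl) sulfide is oxidised with NaIO4 in aqueous MeOH to bis(trimethylsilylmethyl) sulfoxide F1. Heating F1 with 7 in DMPU at about 100 °C should move one silyl group from carbon to oxygen, after which the silanolate removes the second silyl group; this releases ylide 9 and hexamethyldisiloxane under neutral conditions, and 9 is trapped by 7 to give 10 with the same facial preference.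

Step 8 (arylation). Capture of the oxocarbenium ion may show poor exo selectivity, or aryl transfer from zinc may be slow so that the cation eliminates to the enol ether. The fallback sets out from lactone 10 and comes back at 17; it forms the C1–aryl bond by carbonyl addition and closes the oxolane afterwards. Aryllithium 15 is added to 10 in THF at −78 °C to give the hemiketal F2 (in equilibrium with its open hydroxy ketone). NaBH4 in MeOH reduces F2 through the open form to the diol F3, as a mixture at the new carbinol. Catalytic TsOH in CH2Cl2 at 0 °C then ionises the carbinol next to the para-benzyloxy aryl group, and the other hydroxyl closes the ring on the benzylic cation. Ring closure under product-stability control should place the aryl trans to the thiolane CH2 on the neighbouring carbon, giving 17.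

Step 9 (desulfurisation). Alongside C–S cleavage, Raney nickel may hydrogenolyse or epimerise the two benzylic C–O bonds of the fully assembled diaryl oxolane. The fallback sets out from lactone 10 and comes back at 18; it removes sulfur before the second benzylic C–O bond exists and gives up the bicyclic bias for control by the adjacent methyl group. Raney Ni in EtOH at rt converts 10 into (3S,4R,5R)-5-[3-(benzyloxy)-4,5-dimethoxyphenyl]-3,4-dimethyloxolan-2-one F4; any ring-opened acid formed there is removed by a bicarbonate wash. i-Bu2AlH at −78 °C gives the lactol F5, and Ac2O/pyridine/DMAP gives the acetate F6. Diarylzinc 16 with BF3·OEt2 in CH2Cl2 at low temperature should then add to the monocyclic oxocarbenium ion trans to the C3 methyl group, the known preference for 3-methyl-substituted five-membered oxocarbenium ions, to give 18.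

**Further compounds**
F1 | step 4 | bis(trimethylsilylmethyl) sulfoxide | C[Si](C)(C)CS(=O)C[Si](C)(C)C
F2 | step 8 | (3R,3aR,6aS)-1-[4-(benzyloxy)-3-methoxyphenyl]-3-[3-(benzyloxy)-4,5-dimethoxyphenyl]tetrahydro-1H,3H-thieno[3,4-c]furan-1-ol (hemiketal, C1 unassigned) | OC1(c2ccc(OCc3ccccc3)c(OC)c2)O[C@@H](c2cc(OCc3ccccc3)c(OC)c(OC)c2)[C@@H]2CSC[C@H]12
F3 | step 8 | cis-3,4-disubstituted thiolane diol: (R)-[3-(benzyloxy)-4,5-dimethoxyphenyl](hydroxy)methyl on one ring carbon, [4-(benzyloxy)-3-methoxyphenyl](hydroxy)methyl (both epimers) on the other | O[C@@H](c1cc(OCc2ccccc2)c(OC)c(OC)c1)[C@@H]1CSC[C@@H]1C(O)c1ccc(OCc2ccccc2)c(OC)c1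
F4 | step 9 | (3S,4R,5R)-5-[3-(benzyloxy)-4,5-dimethoxyphenyl]-3,4-dimethyloxolan-2-one | O=C1O[C@@H](c2cc(OCc3ccccc3)c(OC)c(OC)c2)[C@H](C)[C@@H]1C
F5 | step 9 | (3S,4R,5R)-5-[3-(benzyloxy)-4,5-dimethoxyphenyl]-3,4-dimethyloxolan-2-ol, both C2 epimers | OC1O[C@@H](c2cc(OCc3ccccc3)c(OC)c(OC)c2)[C@H](C)[C@@H]1C
F6 | step 9 | (3S,4R,5R)-5-[3-(benzyloxy)-4,5-dimethoxyphenyl]-3,4-dimethyloxolan-2-yl acetate, both C2 epimers | CC(=O)OC1O[C@@H](c2cc(OCc3ccccc3)c(OC)c(OC)c2)[C@H](C)[C@@H]1C
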